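**Strategy.** Ring A is not brought in as an arene but grown from the acyl end of the chain. Its oxygens at C3 and C5 are meta to each other and C1 carries the C7 methylene, which is the pattern left when a 3,5,7-trioxo ester folds onto itself. The C1–C6 bond of ring A is therefore formed by an intramolecular aldol reaction that turns an open-chain triketo ester into a 6-alkyl-2,4-dihydroxybenzoate in one operation. The precursor already holds ring B (phenol as MOM ether) and both stereocentres: C8′ from an auxiliary-controlled benzylation, C8 from a catalyst-controlled methyl conjugate addition. The ester left on C6 then secures mono-O-methylation before it is removed, and the C4 hydroxyl is added by directed lithiation.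

Key step: step 12

Remark: lignan numbering is used (ring A C1–C6, then C7, C8 and the C9 methyl; primed locants for the ring B half); the target is (8R,8′R).

Assumption: with (E)-enethioates the CuBr complex of (R)-1-[(Sp)-2-(diphenylphosphino)ferrocenyl]ethyldicyclohexylphosphine is taken to deliver the Grignard alkyl group to the Re face of C-β; step 9 needs Si-face delivery and therefore uses the enantiomeric ligand, and because the step is catalyst-controlled the other ligand enantiomer would simply be taken if the sense proved opposite.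

Remark: the thioester Wittig reagent is not assumed to be a catalogue item and is made in steps 6 and 7.

**Route**

Step 1
Reactants: 1 syringaldehyde
Product: 2 3,5-dimethoxy-4-(methoxymethoxy)benzaldehyde
Conditions: MOMCl, i-Pr2NEt, CH2Cl2, 0 °C → rt
Reagents that add atoms: chloromethyl methyl ether, COCCl
Why: O-alkylation of the phenol by the α-chloro ether (Williamson-type acetal formation) should mask the ring B hydroxyl with a group that tolerates bases, hydrides and organometallics and leaves with acid at the very end.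

Step 2
Reactants: 2 3,5-dimethoxy-4-(methoxymethoxy)benzaldehyde
Product: 3 [3,5-dimethoxy-4-(methoxymethoxy)phenyl]methanol
Conditions: NaBH4, MeOH, 0 °C
Reagents that add atoms: none
Why: Borohydride reduction of an aryl aldehyde; nothing else in 2 is reducible.

Step 3
Reactants: 3 [3,5-dimethoxy-4-(methoxymethoxy)phenyl]methanol
Product: 4 5-(bromomethyl)-1,3-dimethoxy-2-(methoxymethoxy)benzene
Conditions: CBr4, PPh3, CH2Cl2, 0 °C; used at once
Reagents that add atoms: carbon tetrabromide, BrC(Br)(Br)Br
Why: The Appel bromination runs under neutral conditions, so the acid-labile MOM acetal should survive where HBr-based methods would threaten it.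

Step 4
Reactants: 4 5-(bromomethyl)-1,3-dimethoxy-2-(methoxymethoxy)benzene; 5 (S)-4-benzyl-3-propionyloxazolidin-2-one
Product: 7 (S)-4-benzyl-3-[(R)-3-[3,5-dimethoxy-4-(methoxymethoxy)phenyl]-2-methylpropanoyl]oxazolidin-2-one, via sodium Z-enolate 6 (not isolated)
Conditions: NaN(SiMe3)2, THF, −78 °C; then 4, −78 → −40 °C
Reagents that add atoms: none
Why: Evans asymmetric alkylation: the chelated Z-enolate should be attacked by the benzylic bromide on the face opposite the benzyl group of the auxiliary, which sets C8′ as R.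

Step 5
Reactants: 7 (S)-4-benzyl-3-[(R)-3-[3,5-dimethoxy-4-(methoxymethoxy)phenyl]-2-methylpropanoyl]oxazolidin-2-one
Product: 8 (R)-3-[3,5-dimethoxy-4-(methoxymethoxy)phenyl]-2-methylpropan-1-ol
Conditions: LiBH4, MeOH (1 equiv), THF, 0 °C
Reagents that add atoms: none
Why: Reductive cleavage of the N-acyl oxazolidinone by LiBH4 attacks the exocyclic carbonyl, frees the auxiliary for recovery and should leave the α-stereocentre untouched.

Step 6
Reactants: 9 bromoacetyl bromide
Product: 10 S-ethyl 2-bromoethanethioate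
Conditions: EtSH, pyridine, CH2Cl2, −10 °C
Reagents that add atoms: ethanethiol, CCS
Why: S-acylation of the thiol by the acyl bromide is much faster at low temperature than SN2 displacement at the α-carbon, so the bromo thioester should form cleanly.

Step 7
Reactants: 10 S-ethyl 2-bromoethanethioate
Product: 12 S-ethyl 2-(triphenyl-λ5-phosphanylidene)ethanethioate, via phosphonium bromide 11 (not isolated)
Conditions: PPh3, toluene, rt; then aq. Na2CO3, CH2Cl2
Reagents that add atoms: triphenylphosphine, c1ccc(cc1)P(c1ccccc1)c1ccccc1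
Why: SN2 quaternisation of PPh3 by the α-bromo thioester and deprotonation of the acidic phosphonium salt by carbonate is the standard preparation of an acyl-stabilised Wittig reagent.

Step 8
Reactants: 8 (R)-3-[3,5-dimethoxy-4-(methoxymethoxy)phenyl]-2-methylpropan-1-ol; 12 S-ethyl 2-(triphenyl-λ5-phosphanylidene)ethanethioate
Product: 14 S-ethyl (R,E)-5-[3,5-dimethoxy-4-(methoxymethoxy)phenyl]-4-methylpent-2-enethioate, via aldehyde 13 (not isolated)
Conditions: Dess–Martin periodinane, NaHCO3, CH2Cl2, 0 °C → rt; then 12, rt → 40 °C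
Reagents that add atoms: none
Why: Dess–Martin oxidation followed in the same flask by Wittig olefination with the stabilised ylide should give the E-enethioate without isolation of the epimerisable α-branched aldehyde.

Step 9
Reactants: 14 S-ethyl (R,E)-5-[3,5-dimethoxy-4-(methoxymethoxy)phenyl]-4-methylpent-2-enethioate
Product: 16 S-ethyl (3R,4R)-5-[3,5-dimethoxy-4-(methoxymethoxy)phenyl]-3,4-dimethylpentanethioate, via magnesium enolate 15 (not isolated)
Conditions: MeMgBr, CuBr·SMe2 (5 mol %), (S)-1-[(Rp)-2-(diphenylphosphino)ferrocenyl]ethyldicyclohexylphosphine (6 mol %), t-BuOMe, −75 °C; then aq. NH4Cl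
Reagents that add atoms: methylmagnesium bromide, C[Mg]Br
Why: Copper-catalysed asymmetric conjugate addition of a Grignard reagent to an α,β-unsaturated thioester; the chiral diphosphine–copper complex should deliver methyl to the Si face of C-β and so set C8 as R under catalyst control, with the γ-stereocentre a minor influence.

Step 10
Reactants: 16 S-ethyl (3R,4R)-5-[3,5-dimethoxy-4-(methoxymethoxy)phenyl]-3,4-dimethylpentanethioate
Product: 17 (3R,4R)-5-[3,5-dimethoxy-4-(methoxymethoxy)phenyl]-N-methoxy-N,3,4-trimethylpentanamide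
Conditions: MeNH(OMe)·HCl, i-PrMgCl (premixed), THF, −20 → 0 °C; then aq. NH4Cl
Reagents that add atoms: N,O-dimethylhydroxylamine hydrochloride, CNOC.Cl
Why: Aminolysis of the thioester by the magnesium amide gives the Weinreb amide, an acyl donor that holds a carbanion as a stable chelated adduct and is far less prone to α-deprotonation by a polyanion than the thioester.

Step 11
Reactants: 17 (3R,4R)-5-[3,5-dimethoxy-4-(methoxymethoxy)phenyl]-N-methoxy-N,3,4-trimethylpentanamide; 18 methyl 3,5-dioxohexanoate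
Product: 20 methyl (9R,10R)-11-[3,5-dimethoxy-4-(methoxymethoxy)phenyl]-9,10-dimethyl-3,5,7-trioxoundecanoate, via trilithium trianion 19 (not isolated)
Conditions: 18 (2 equiv), LiN(i-Pr)2 (6.0 equiv), THF, −78 → 0 °C; then 17, −78 → 0 °C; AcOH quench at −78 °C; crude 20 used directly
Reagents that add atoms: none
Why: Threefold deprotonation leaves the terminal methyl carbanion as the only strongly nucleophilic site, and its acylation by the Weinreb amide (terminal acylation of a 1,3-dicarbonyl polyanion) should give the triketo ester on protonation; the stereocentres lie β and γ to the new ketone and cannot epimerise.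

Step 12
Reactants: 20 methyl (9R,10R)-11-[3,5-dimethoxy-4-(methoxymethoxy)phenyl]-9,10-dimethyl-3,5,7-trioxoundecanoate
Product: 22 methyl 6-[(2R,3R)-4-[3,5-dimethoxy-4-(methoxymethoxy)phenyl]-2,3-dimethylbutyl]-2,4-dihydroxybenzoate, via cyclic aldol 21 (not isolated)
Conditions: aq. NaHCO3/Na2CO3 buffer (pH ≈ 9.5)–MeOH 1:1, 0 °C → rt, then 40 °C; aq. NaH2PO4 to pH 6
Reagents that add atoms: none
Why: In weak base the enolate of the C2 methylene (between the ester and the C3 ketone) adds to the C7 ketone, the β-hydroxy ketone 21 loses one molecule of water by E1cB elimination, and the two remaining ring carbonyls (chain C3 and C5) enolise, so the ring ends as a resorcinol whose former acyl carbon is C1 of ring A. The closest known reaction type is the polyketide-like aldol cyclisation of 3,5,7-trioxoalkanoates to 6-alkyl-2,4-dihydroxybenzoates (orsellinate formation). Ring A closes in the 6-(enolendo)-exo-trig mode, with the new C1–C6 bond in the ring and the attacked carbonyl oxygen outside it. No stereocentre is created (those of 21 vanish on aromatisation), and C8 sits β to the nearest carbonyl, so neither it nor C8′ can epimerise. The step needs aldol closure (C2 onto C7) to beat Claisen closure (C6 onto the ester carbon) and lactonisation to a pyranone: at pH 9–10 only the doubly activated methylenes are ionised, the methyl ester is a poorer electrophile than the unhindered dialkyl ketone, and aromatisation makes the aldol path irreversible. Acid is avoided so that the ring B MOM ether stays in place for step 13.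

Step 13
Reactants: 22 methyl 6-[(2R,3R)-4-[3,5-dimethoxy-4-(methoxymethoxy)phenyl]-2,3-dimethylbutyl]-2,4-dihydroxybenzoate
Product: 23 methyl 6-[(2R,3R)-4-[3,5-dimethoxy-4-(methoxymethoxy)phenyl]-2,3-dimethylbutyl]-2-hydroxy-4-methoxybenzoate
Conditions: MeI (1.1 equiv), K2CO3, acetone, rt
Reagents that add atoms: iodomethane, CI
Why: Williamson methylation; the 2-hydroxyl is hydrogen-bonded to the ester carbonyl and hindered, so only the 4-hydroxyl should react, which guarantees mono-methylation (once the ester is gone either hydroxyl would lead to the same ring A pattern, so only the number of methyl groups matters).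

Step 14
Reactants: 23 methyl 6-[(2R,3R)-4-[3,5-dimethoxy-4-(methoxymethoxy)phenyl]-2,3-dimethylbutyl]-2-hydroxy-4-methoxybenzoate
Product: 25 3-[(2R,3R)-4-[3,5-dimethoxy-4-(methoxymethoxy)phenyl]-2,3-dimethylbutyl]-5-methoxyphenol, via salicylic acid 24 (not isolated)
Conditions: KOH, DMSO–H2O 4:1, 90 °C; then AcOH to pH 6, 100 °C
Reagents that add atoms: none
Why: Saponification of the hindered salicylate followed by thermal protodecarboxylation of the electron-rich 2-hydroxybenzoic acid (ipso protonation, then loss of CO2 as from a β-keto acid) should leave C6–H; the medium stays basic or near neutral, so the MOM ether should survive, and any that is lost is restored in step 15.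

Step 15
Reactants: 25 3-[(2R,3R)-4-[3,5-dimethoxy-4-(methoxymethoxy)phenyl]-2,3-dimethylbutyl]-5-methoxyphenol
Product: 26 5-[(2R,3R)-4-[3-methoxy-5-(methoxymethoxy)phenyl]-2,3-dimethylbutyl]-1,3-dimethoxy-2-(methoxymethoxy)benzene
Conditions: MOMCl, i-Pr2NEt, CH2Cl2, 0 °C → rt
Reagents that add atoms: chloromethyl methyl ether, COCCl
Why: O-alkylation of the ring A phenol installs the directing group for the lithiation and a protecting group that leaves together with the one on ring B.

Step 16
Reactants: 26 5-[(2R,3R)-4-[3-methoxy-5-(methoxymethoxy)phenyl]-2,3-dimethylbutyl]-1,3-dimethoxy-2-(methoxymethoxy)benzene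
Product: 29 4-[(2R,3R)-4-[3,5-dimethoxy-4-(methoxymethoxy)phenyl]-2,3-dimethylbutyl]-2-methoxy-6-(methoxymethoxy)phenol, via aryllithium 27 (not isolated), via lithium aryltrimethoxyborate 28 (not isolated)
Conditions: n-BuLi, THF, 0 °C; B(OMe)3, −78 °C → rt; AcOH, 30% aq. H2O2, 0 °C → rt
Reagents that add atoms: hydrogen peroxide, OO
Why: Directed ortho-metalation should occur at C4 of ring A, the only position flanked by two coordinating oxygens (OMe and OMOM; ring B has no hydrogen next to its MOM ether), and borylation followed by oxidative aryl migration from boron to oxygen gives the phenol.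

Step 17
Reactants: 29 4-[(2R,3R)-4-[3,5-dimethoxy-4-(methoxymethoxy)phenyl]-2,3-dimethylbutyl]-2-methoxy-6-(methoxymethoxy)phenol
Product: 30 sauriol B
Conditions: HCl (4 M in dioxane), MeOH, 0 °C → rt, under argon
Reagents that add atoms: none
Why: Acid-catalysed transacetalisation to methanol should remove both MOM ethers at once; the aryl methyl ethers and the stereocentres, which have no ionisable neighbour, are not affected.

**Compound list**

1 | syringaldehyde (4-hydroxy-3,5-dimethoxybenzaldehyde) | COc1cc(C=O)cc(OC)c1O | starting material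
2 | 3,5-dimethoxy-4-(methoxymethoxy)benzaldehyde | COCOc1c(OC)cc(C=O)cc1OC | intermediate
3 | [3,5-dimethoxy-4-(methoxymethoxy)phenyl]methanol | COCOc1c(OC)cc(CO)cc1OC | intermediate
4 | 5-(bromomethyl)-1,3-dimethoxy-2-(methoxymethoxy)benzene | COCOc1c(OC)cc(CBr)cc1OC | intermediate
5 | (S)-4-benzyl-3-propionyloxazolidin-2-one | CCC(=O)N1[C@@H](Cc2ccccc2)COC1=O | starting material
6 | sodium (Z)-enolate of 5 | C/C=C(\[O-])N1[C@@H](Cc2ccccc2)COC1=O.[Na+] | intermediate
7 | (S)-4-benzyl-3-[(R)-3-[3,5-dimethoxy-4-(methoxymethoxy)phenyl]-2-methylpropanoyl]oxazolidin-2-one | C[C@H](Cc1cc(OC)c(OCOC)c(OC)c1)C(=O)N1[C@@H](Cc2ccccc2)COC1=O | intermediate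
8 | (R)-3-[3,5-dimethoxy-4-(methoxymethoxy)phenyl]-2-methylpropan-1-ol | C[C@H](Cc1cc(OC)c(OCOC)c(OC)c1)CO | intermediate
9 | bromoacetyl bromide | BrCC(Br)=O | starting material
10 | S-ethyl 2-bromoethanethioate | CCSC(=O)CBr | intermediate
11 | [2-(ethylsulfanyl)-2-oxoethyl]triphenylphosphonium bromide | CCSC(=O)C[P+](c1ccccc1)(c1ccccc1)c1ccccc1.[Br-] | intermediate
12 | S-ethyl 2-(triphenyl-λ5-phosphanylidene)ethanethioate | CCSC(=O)C=P(c1ccccc1)(c1ccccc1)c1ccccc1 | intermediate
13 | (R)-3-[3,5-dimethoxy-4-(methoxymethoxy)phenyl]-2-methylpropanal | C[C@H](Cc1cc(OC)c(OCOC)c(OC)c1)C=O | intermediate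
14 | S-ethyl (R,E)-5-[3,5-dimethoxy-4-(methoxymethoxy)phenyl]-4-methylpent-2-enethioate | CCSC(=O)/C=C/[C@H](C)Cc1cc(OC)c(OCOC)c(OC)c1 | intermediate
15 | bromomagnesium enolate of 16 (enolate geometry not defined) | CCSC(O[Mg]Br)=C[C@@H](C)[C@H](C)Cc1cc(OC)c(OCOC)c(OC)c1 | intermediate
16 | S-ethyl (3R,4R)-5-[3,5-dimethoxy-4-(methoxymethoxy)phenyl]-3,4-dimethylpentanethioate | CCSC(=O)C[C@@H](C)[C@H](C)Cc1cc(OC)c(OCOC)c(OC)c1 | intermediate
17 | (3R,4R)-5-[3,5-dimethoxy-4-(methoxymethoxy)phenyl]-N-methoxy-N,3,4-trimethylpentanamide | CON(C)C(=O)C[C@@H](C)[C@H](C)Cc1cc(OC)c(OCOC)c(OC)c1 | intermediate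
18 | methyl 3,5-dioxohexanoate | CC(=O)CC(=O)CC(=O)OC | starting material
19 | trilithium salt of the 2,4,6-trianion of 18 | [Li+].[Li+].[Li+].[CH2-]C(=O)[CH-]C(=O)[CH-]C(=O)OC | intermediate
20 | methyl (9R,10R)-11-[3,5-dimethoxy-4-(methoxymethoxy)phenyl]-9,10-dimethyl-3,5,7-trioxoundecanoate | COC(=O)CC(=O)CC(=O)CC(=O)C[C@@H](C)[C@H](C)Cc1cc(OC)c(OCOC)c(OC)c1 | intermediate
21 | methyl 2-[(2R,3R)-4-[3,5-dimethoxy-4-(methoxymethoxy)phenyl]-2,3-dimethylbutyl]-2-hydroxy-4,6-dioxocyclohexane-1-carboxylate (ring stereocentres not defined) | COC(=O)C1C(=O)CC(=O)CC1(O)C[C@@H](C)[C@H](C)Cc1cc(OC)c(OCOC)c(OC)c1 | intermediate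
22 | methyl 6-[(2R,3R)-4-[3,5-dimethoxy-4-(methoxymethoxy)phenyl]-2,3-dimethylbutyl]-2,4-dihydroxybenzoate | COC(=O)c1c(O)cc(O)cc1C[C@@H](C)[C@H](C)Cc1cc(OC)c(OCOC)c(OC)c1 | intermediate
23 | methyl 6-[(2R,3R)-4-[3,5-dimethoxy-4-(methoxymethoxy)phenyl]-2,3-dimethylbutyl]-2-hydroxy-4-methoxybenzoate | COC(=O)c1c(O)cc(OC)cc1C[C@@H](C)[C@H](C)Cc1cc(OC)c(OCOC)c(OC)c1 | intermediate
24 | 6-[(2R,3R)-4-[3,5-dimethoxy-4-(methoxymethoxy)phenyl]-2,3-dimethylbutyl]-2-hydroxy-4-methoxybenzoic acid | OC(=O)c1c(O)cc(OC)cc1C[C@@H](C)[C@H](C)Cc1cc(OC)c(OCOC)c(OC)c1 | intermediate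
25 | 3-[(2R,3R)-4-[3,5-dimethoxy-4-(methoxymethoxy)phenyl]-2,3-dimethylbutyl]-5-methoxyphenol | COc1cc(O)cc(C[C@@H](C)[C@H](C)Cc2cc(OC)c(OCOC)c(OC)c2)c1 | intermediate
26 | 5-[(2R,3R)-4-[3-methoxy-5-(methoxymethoxy)phenyl]-2,3-dimethylbutyl]-1,3-dimethoxy-2-(methoxymethoxy)benzene | COCOc1cc(OC)cc(C[C@@H](C)[C@H](C)Cc2cc(OC)c(OCOC)c(OC)c2)c1 | intermediate
27 | [4-[(2R,3R)-4-[3,5-dimethoxy-4-(methoxymethoxy)phenyl]-2,3-dimethylbutyl]-2-methoxy-6-(methoxymethoxy)phenyl]lithium | [Li]c1c(OC)cc(C[C@@H](C)[C@H](C)Cc2cc(OC)c(OCOC)c(OC)c2)cc1OCOC | intermediate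
28 | lithium trimethoxy[4-[(2R,3R)-4-[3,5-dimethoxy-4-(methoxymethoxy)phenyl]-2,3-dimethylbutyl]-2-methoxy-6-(methoxymethoxy)phenyl]borate | [Li+].CO[B-](OC)(OC)c1c(OC)cc(C[C@@H](C)[C@H](C)Cc2cc(OC)c(OCOC)c(OC)c2)cc1OCOC | intermediate
29 | 4-[(2R,3R)-4-[3,5-dimethoxy-4-(methoxymethoxy)phenyl]-2,3-dimethylbutyl]-2-methoxy-6-(methoxymethoxy)phenol | COCOc1cc(C[C@@H](C)[C@H](C)Cc2cc(OC)c(OCOC)c(OC)c2)cc(OC)c1O | intermediate
30 | sauriol B, 5-[(2R,3R)-4-(4-hydroxy-3,5-dimethoxyphenyl)-2,3-dimethylbutyl]-3-methoxybenzene-1,2-diol | COc1cc(C[C@@H](C)[C@H](C)Cc2cc(OC)c(O)c(OC)c2)cc(O)c1O | target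

**Step count and risk**

Total step count: 17 (steps 6 and 7 are a two-step side branch that makes the Wittig reagent).
Longest linear sequence: 15 steps (steps 1–5 and 8–17, from syringaldehyde).

The three steps most likely to fail:

Step 12. The ring may close in the Claisen sense (C6 onto the ester) or lactonise to a pyranone instead of following the aldol path, or the cyclised intermediate may stall before dehydration. The fallback makes the same resorcylate by a Michael–Claisen annulation. It sets out from thioester 16 and comes back at 22.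
- Reduction of 16 with i-Bu2AlH (CH2Cl2, −65 °C) should give the aldehyde (3R,4R)-5-[3,5-dimethoxy-4-(methoxymethoxy)phenyl]-3,4-dimethylpentanal F1.
- Wittig reaction of F1 with commercial 1-(triphenylphosphoranylidene)propan-2-one (toluene, 80 °C) should give the enone (3E,6R,7R)-8-[3,5-dimethoxy-4-(methoxymethoxy)phenyl]-6,7-dimethyloct-3-en-2-one F2.
- Dimethyl malonate with NaOMe in refluxing MeOH adds to F2 in the Michael sense to give dimethyl 2-[(6R,7R)-8-[3,5-dimethoxy-4-(methoxymethoxy)phenyl]-6,7-dimethyl-2-oxooctan-4-yl]propanedioate F3.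
- In the same flask the methyl ketone enolate of F3 closes onto one ester to give methyl 2-[(2R,3R)-4-[3,5-dimethoxy-4-(methoxymethoxy)phenyl]-2,3-dimethylbutyl]-4,6-dioxocyclohexane-1-carboxylate F4.
- Oxidative aromatisation of F4 (catalytic I2, DMSO, 80 °C), a known way from cyclohexane-1,3-diones to resorcinols, then gives 22.

In this variant the ring carbons are joined in an order that leaves no choice between aldol and Claisen modes.

Step 11. Proton transfer from the amide to the very basic trianion, or incomplete trianion formation, may leave the amide unconsumed. The fallback uses a less basic dianion and a masked ester. It sets out from 17 and comes back at 20.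
- Commercial 2,2,6-trimethyl-4H-1,3-dioxin-4-one is C-acetylated (LiN(SiMe3)2, THF, −78 °C; acetyl chloride) to 2,2-dimethyl-6-(2-oxopropyl)-4H-1,3-dioxin-4-one F5.
- The dianion of F5 (LiN(i-Pr)2, 2 equiv, THF, −78 °C) should be acylated by 17 at its terminal carbon to give 6-[(6R,7R)-8-[3,5-dimethoxy-4-(methoxymethoxy)phenyl]-6,7-dimethyl-2,4-dioxooctyl]-2,2-dimethyl-4H-1,3-dioxin-4-one F6.
- Heating F6 in toluene with methanol (110 °C) expels acetone by retro-cycloaddition, and the acylketene is trapped as the methyl ester 20.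

Step 9. Facial selectivity may be poor if the catalyst and the γ-stereocentre are mismatched, or the sense of induction may be opposite to the one assumed. The fallback replaces catalyst control by auxiliary control. It sets out from alcohol 8 and comes back at 17.
- One-pot Dess–Martin oxidation and Wittig reaction of 8 with commercial methyl (triphenylphosphoranylidene)acetate should give methyl (R,E)-5-[3,5-dimethoxy-4-(methoxymethoxy)phenyl]-4-methylpent-2-enoate F7.
- LiOH in THF–H2O hydrolyses F7 to (R,E)-5-[3,5-dimethoxy-4-(methoxymethoxy)phenyl]-4-methylpent-2-enoic acid F8.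
- Coupling of F8 with (R)-4-phenyloxazolidin-2-one (DCC, DMAP, CH2Cl2) gives (R)-3-[(R,E)-5-[3,5-dimethoxy-4-(methoxymethoxy)phenyl]-4-methylpent-2-enoyl]-4-phenyloxazolidin-2-one F9.
- MeMgBr with CuBr·SMe2 (THF, −20 °C) should add methyl to the chelated s-cis enoyl imide anti to the phenyl group, that is to the Si face of C-β, and give (R)-3-[(3R,4R)-5-[3,5-dimethoxy-4-(methoxymethoxy)phenyl]-3,4-dimethylpentanoyl]-4-phenyloxazolidin-2-one F10.
- Transamidation of F10 with Me3Al and MeNH(OMe)·HCl (CH2Cl2, 0 °C) releases the auxiliary and gives 17.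

**Further compounds**

F1 | step 12 | (3R,4R)-5-[3,5-dimethoxy-4-(methoxymethoxy)phenyl]-3,4-dimethylpentanal | O=CC[C@@H](C)[C@H](C)Cc1cc(OC)c(OCOC)c(OC)c1
F2 | step 12 | (3E,6R,7R)-8-[3,5-dimethoxy-4-(methoxymethoxy)phenyl]-6,7-dimethyloct-3-en-2-one | CC(=O)/C=C/C[C@@H](C)[C@H](C)Cc1cc(OC)c(OCOC)c(OC)c1
F3 | step 12 | dimethyl 2-[(6R,7R)-8-[3,5-dimethoxy-4-(methoxymethoxy)phenyl]-6,7-dimethyl-2-oxooctan-4-yl]propanedioate (C4 not defined) | COC(=O)C(C(=O)OC)C(CC(C)=O)C[C@@H](C)[C@H](C)Cc1cc(OC)c(OCOC)c(OC)c1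
F4 | step 12 | methyl 2-[(2R,3R)-4-[3,5-dimethoxy-4-(methoxymethoxy)phenyl]-2,3-dimethylbutyl]-4,6-dioxocyclohexane-1-carboxylate (ring stereocentres not defined) | COC(=O)C1C(=O)CC(=O)CC1C[C@@H](C)[C@H](C)Cc1cc(OC)c(OCOC)c(OC)c1
F5 | step 11 | 2,2-dimethyl-6-(2-oxopropyl)-4H-1,3-dioxin-4-one | CC(=O)CC1=CC(=O)OC(C)(C)O1
F6 | step 11 | 6-[(6R,7R)-8-[3,5-dimethoxy-4-(methoxymethoxy)phenyl]-6,7-dimethyl-2,4-dioxooctyl]-2,2-dimethyl-4H-1,3-dioxin-4-one | CC1(C)OC(=O)C=C(CC(=O)CC(=O)C[C@@H](C)[C@H](C)Cc2cc(OC)c(OCOC)c(OC)c2)O1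
F7 | step 9 | methyl (R,E)-5-[3,5-dimethoxy-4-(methoxymethoxy)phenyl]-4-methylpent-2-enoate | COC(=O)/C=C/[C@H](C)Cc1cc(OC)c(OCOC)c(OC)c1
F8 | step 9 | (R,E)-5-[3,5-dimethoxy-4-(methoxymethoxy)phenyl]-4-methylpent-2-enoic acid | OC(=O)/C=C/[C@H](C)Cc1cc(OC)c(OCOC)c(OC)c1
F9 | step 9 | (R)-3-[(R,E)-5-[3,5-dimethoxy-4-(methoxymethoxy)phenyl]-4-methylpent-2-enoyl]-4-phenyloxazolidin-2-one | O=C(/C=C/[C@H](C)Cc1cc(OC)c(OCOC)c(OC)c1)N1[C@H](c2ccccc2)COC1=O
F10 | step 9 | (R)-3-[(3R,4R)-5-[3,5-dimethoxy-4-(methoxymethoxy)phenyl]-3,4-dimethylpentanoyl]-4-phenyloxazolidin-2-one | O=C(C[C@@H](C)[C@H](C)Cc1cc(OC)c(OCOC)c(OC)c1)N1[C@H](c2ccccc2)COC1=O
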